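**Plan**

Locants are carotenoid locants: ring A (C1–C6) is the 3-hydroxycyclohexene ring carrying the C7≡C8 alkyne, ring B (C1'–C6') is the trans-5',6'-diol ring; the target is the all-E (3R,5'R,6'R) triol.
Last cut: the C12'–C13' single bond of the C11'=C12'–C13'(CH3)=C14' diene. C11' and C14' carry only hydrogen and each is flanked by a further double bond (C9'=C10', C15=C15'), so both flanking alkenes are taken back to alkynes: a C24 methyl-capped 1,3-enyne (C13'≡C14', ring A half) and a C16 terminal 1,3-enyne (C11'≡C12', ring B half).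
Forward, the two enynes are joined by a titanium-mediated reductive alkyne–alkyne cross-coupling through a transient titanacyclopentadiene: two alkyne carbons of like polarity are united, and the C12'–C13' bond and both E double bonds form in one operation; the extra unsaturation is the only activating device and is consumed in the event.
C24 half: cuts at C15=C15' and C11=C12 (Horner–Wadsworth–Emmons) and at C6–C7 (Sonogashira coupling of a ring A enol triflate); C16 half: cuts at C9'=C10' and C7'=C8' (Horner–Wadsworth–Emmons).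
Stereochemistry: C3 from commercially available (4R,6R)-4-hydroxy-2,2,6-trimethylcyclohexanone; C5' and C6' from Sharpless asymmetric epoxidation of β-cyclogeraniol and anti hydrolysis of the epoxide at C5'; double-bond geometry from E-selective olefinations and from syn addition across both alkynes in the coupling.
Silyl ethers on O3, O5' and O6' protect the hydroxyl groups during the coupling and are removed together in the last step.

Key step: step 16

**Route**

Step 1
Reactants: 1 (4R,6R)-4-hydroxy-2,2,6-trimethylcyclohexan-1-one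
Product: 2 (4R,6R)-4-[(tert-butyldimethylsilyl)oxy]-2,2,6-trimethylcyclohexan-1-one
Conditions: tBuMe2SiCl, imidazole, DMF, rt
Reagents that add atoms: tert-butyldimethylsilyl chloride, CC(C)(C)[Si](C)(C)Cl
Why: Silylation of the secondary alcohol with a silyl chloride and imidazole is a standard protection that leaves the ketone and the carbinol stereocentre untouched.

Step 2
Reactants: 2 (4R,6R)-4-[(tert-butyldimethylsilyl)oxy]-2,2,6-trimethylcyclohexan-1-one
Product: 3 (4R)-4-[(tert-butyldimethylsilyl)oxy]-2,6,6-trimethylcyclohex-1-en-1-yl trifluoromethanesulfonate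
Conditions: LiN(iPr)2, THF, −78 °C; then PhNTf2, −78 °C to rt
Reagents that add atoms: N-phenylbis(trifluoromethanesulfonimide), O=S(=O)(N(c1ccccc1)S(=O)(=O)C(F)(F)F)C(F)(F)F
Why: The ketone can enolise only toward its methyl-bearing α-carbon (the other α-carbon is quaternary), so enolate O-triflation should give the single tetrasubstituted enol triflate, erasing the α-methyl stereocentre and leaving the silyloxy-bearing centre (future C3, R) unchanged.

Step 3
Reactants: 3 (4R)-4-[(tert-butyldimethylsilyl)oxy]-2,6,6-trimethylcyclohex-1-en-1-yl trifluoromethanesulfonate; 4 (2E)-3-methylpent-2-en-4-yn-1-ol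
Product: 5 (2E)-5-[(4R)-4-[(tert-butyldimethylsilyl)oxy]-2,6,6-trimethylcyclohex-1-en-1-yl]-3-methylpent-2-en-4-yn-1-ol
Conditions: Pd(PPh3)4 (cat.), CuI (cat.), Et3N, DMF, rt
Reagents that add atoms: none
Why: Sonogashira coupling of a cyclohexenyl triflate with a terminal alkyne is well precedented for hindered ring triflates, tolerates the free allylic alcohol and forms the C6–C7 bond with the E geometry of the enynol retained.

Step 4
Reactants: 5 (2E)-5-[(4R)-4-[(tert-butyldimethylsilyl)oxy]-2,6,6-trimethylcyclohex-1-en-1-yl]-3-methylpent-2-en-4-yn-1-ol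
Product: 6 (2E)-5-[(4R)-4-[(tert-butyldimethylsilyl)oxy]-2,6,6-trimethylcyclohex-1-en-1-yl]-3-methylpent-2-en-4-ynal
Conditions: MnO2, CH2Cl2, rt
Reagents that add atoms: none
Why: Activated MnO2 oxidises allylic alcohols selectively to enals without touching the alkyne, the silyl ether or the olefin geometry.

Step 5
Reactants: 6 (2E)-5-[(4R)-4-[(tert-butyldimethylsilyl)oxy]-2,6,6-trimethylcyclohex-1-en-1-yl]-3-methylpent-2-en-4-ynal; 7 diethyl [(2E)-3-cyano-2-methylprop-2-en-1-yl]phosphonate
Product: 8 (2E,4E,6E)-9-[(4R)-4-[(tert-butyldimethylsilyl)oxy]-2,6,6-trimethylcyclohex-1-en-1-yl]-3,7-dimethylnona-2,4,6-trien-8-ynenitrile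
Conditions: NaH, THF, 0 °C; then 6, 0 °C to rt
Reagents that add atoms: none
Why: Horner–Wadsworth–Emmons reaction of the stabilised allylic phosphonate anion with the enal should form C11=C12 mainly as the E isomer, as in classical retinonitrile chemistry, and any 13Z isomer should be removable by chromatography.

Step 6
Reactants: 8 (2E,4E,6E)-9-[(4R)-4-[(tert-butyldimethylsilyl)oxy]-2,6,6-trimethylcyclohex-1-en-1-yl]-3,7-dimethylnona-2,4,6-trien-8-ynenitrile
Product: 9 (2E,4E,6E)-9-[(4R)-4-[(tert-butyldimethylsilyl)oxy]-2,6,6-trimethylcyclohex-1-en-1-yl]-3,7-dimethylnona-2,4,6-trien-8-ynal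
Conditions: iBu2AlH, CH2Cl2, −78 °C; then H2O, SiO2, 0 °C
Reagents that add atoms: water, O
Why: Reduction of a conjugated nitrile with one equivalent of iBu2AlH at low temperature stops at the aluminium aldimine, which hydrolyses to the aldehyde on work-up, the standard nitrile-to-aldehyde reduction of retinonitriles.

Step 7
Reactants: 10 1-bromobut-2-yne; 11 triethyl phosphite
Product: 12 diethyl but-2-yn-1-ylphosphonate
Conditions: neat, 120 °C
Reagents that add atoms: none
Why: Michaelis–Arbuzov reaction of a primary propargylic bromide with triethyl phosphite should give the phosphonate with loss of bromoethane.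

Step 8
Reactants: 9 (2E,4E,6E)-9-[(4R)-4-[(tert-butyldimethylsilyl)oxy]-2,6,6-trimethylcyclohex-1-en-1-yl]-3,7-dimethylnona-2,4,6-trien-8-ynal; 12 diethyl but-2-yn-1-ylphosphonate
Product: 13 (4R)-4-[(tert-butyldimethylsilyl)oxy]-2,6,6-trimethyl-1-[(3E,5E,7E,9E)-3,7-dimethyltrideca-3,5,7,9-tetraene-1,11-diyn-1-yl]cyclohex-1-ene (C24 half)
Conditions: LiN(SiMe3)2, THF, −78 °C; then 9, −78 to 0 °C
Reagents that add atoms: none
Why: Horner–Wadsworth–Emmons reaction of the lithiated propargylic phosphonate at its α-carbon with the polyenal should give the conjugated (E)-enyne (C15=C15'), a reaction type well known for silylated propargylphosphonates.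

Step 9
Reactants: 14 β-cyclocitral (2,6,6-trimethylcyclohex-1-ene-1-carbaldehyde)
Product: 15 β-cyclogeraniol ((2,6,6-trimethylcyclohex-1-en-1-yl)methanol)
Conditions: NaBH4, MeOH, 0 °C
Reagents that add atoms: none
Why: NaBH4 reduces the hindered conjugated aldehyde in the 1,2-sense to the allylic alcohol.

Step 10
Reactants: 15 β-cyclogeraniol ((2,6,6-trimethylcyclohex-1-en-1-yl)methanol)
Product: 16 [(1S,6S)-2,2,6-trimethyl-7-oxabicyclo[4.1.0]heptan-1-yl]methanol
Conditions: Ti(OiPr)4, L-(+)-diethyl tartrate, tBuOOH, 4 Å molecular sieves, CH2Cl2, −20 °C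
Reagents that add atoms: tert-butyl hydroperoxide, CC(C)(C)OO
Why: Sharpless asymmetric epoxidation with L-(+)-diethyl tartrate should deliver oxygen to the alkene face that gives the (1S,6S)-epoxy alcohol, by the same facial rule that gives (2S,3S)-epoxy alcohols from E-allylic alcohols, so the tartrate ligand sets both ring stereocentres.

Step 11
Reactants: 16 [(1S,6S)-2,2,6-trimethyl-7-oxabicyclo[4.1.0]heptan-1-yl]methanol
Product: 17 (1S,2R)-1-(hydroxymethyl)-2,6,6-trimethylcyclohexane-1,2-diol
Conditions: HClO4 (cat.), THF/H2O, 0 °C to rt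
Reagents that add atoms: water, O
Why: Acid-catalysed epoxide hydrolysis should proceed by anti attack of water at the methyl-bearing carbon (C5'), which is less hindered and better able to carry positive charge than the neopentyl C6' next to the hydroxymethyl group, so C5' is inverted and C6' retained to give the trans-diol.

Step 12
Reactants: 17 (1S,2R)-1-(hydroxymethyl)-2,6,6-trimethylcyclohexane-1,2-diol
Product: 18 (1R,2R)-1,2-dihydroxy-2,6,6-trimethylcyclohexane-1-carbaldehyde
Conditions: SO3·pyridine, DMSO, Et3N, CH2Cl2, 0 °C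
Reagents that add atoms: none
Why: Parikh–Doering oxidation converts the primary alcohol into the aldehyde while the tertiary alcohols are inert, and the α-carbon is quaternary so no epimerisation is possible.

Step 13
Reactants: 18 (1R,2R)-1,2-dihydroxy-2,6,6-trimethylcyclohexane-1-carbaldehyde; 19 dimethyl (2-oxopropyl)phosphonate
Product: 20 (3E)-4-[(1R,2R)-1,2-dihydroxy-2,6,6-trimethylcyclohexyl]but-3-en-2-one
Conditions: LiCl, iPr2NEt, MeCN, rt
Reagents that add atoms: none
Why: Horner–Wadsworth–Emmons reaction under the mild Masamune–Roush conditions should give the (E)-enone (C7'=C8') from the α-quaternary aldehyde without deprotonating the tertiary hydroxyl groups.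

Step 14
Reactants: 20 (3E)-4-[(1R,2R)-1,2-dihydroxy-2,6,6-trimethylcyclohexyl]but-3-en-2-one; 21 diethyl [3-(trimethylsilyl)prop-2-yn-1-yl]phosphonate
Product: 23 (1R,2R)-2,6,6-trimethyl-1-[(1E,3E)-3-methylhexa-1,3-dien-5-yn-1-yl]cyclohexane-1,2-diol, via C-silyl enyne diol 22 (not isolated)
Conditions: 21, n-BuLi (excess), THF, −78 °C; then 20, −78 to 0 °C; then MeOH, K2CO3, rt
Reagents that add atoms: none
Why: Horner–Wadsworth–Emmons reaction of the lithiated silylpropargyl phosphonate with the methyl ketone (the two hydroxyl groups consume two equivalents of base) should give mainly the (9'E)-enyne, as precedented for ionone-type ketones, and K2CO3 in methanol then removes the alkynyl silyl group.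

Step 15
Reactants: 23 (1R,2R)-2,6,6-trimethyl-1-[(1E,3E)-3-methylhexa-1,3-dien-5-yn-1-yl]cyclohexane-1,2-diol
Product: 24 (1R,2R)-2,6,6-trimethyl-1-[(1E,3E)-3-methylhexa-1,3-dien-5-yn-1-yl]-1,2-bis[(trimethylsilyl)oxy]cyclohexane (C16 half)
Conditions: Me3SiOTf, 2,6-lutidine, CH2Cl2, −78 to 0 °C
Reagents that add atoms: trimethylsilyl trifluoromethanesulfonate, C[Si](C)(C)OS(=O)(=O)C(F)(F)F
Why: A silyl triflate with 2,6-lutidine silylates even hindered tertiary alcohols at low temperature under basic conditions that should neither ionise the allylic C6' centre nor silylate the terminal alkyne.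

Step 16
Reactants: 13 (4R)-4-[(tert-butyldimethylsilyl)oxy]-2,6,6-trimethyl-1-[(3E,5E,7E,9E)-3,7-dimethyltrideca-3,5,7,9-tetraene-1,11-diyn-1-yl]cyclohex-1-ene; 24 (1R,2R)-2,6,6-trimethyl-1-[(1E,3E)-3-methylhexa-1,3-dien-5-yn-1-yl]-1,2-bis[(trimethylsilyl)oxy]cyclohexane
Product: 27 (3R,5'R,6'R)-3-O-(tert-butyldimethylsilyl)-5',6'-bis-O-(trimethylsilyl)-7,8-didehydro-5',6'-dihydro-β,β-carotene-3,5',6'-triol, via titanacyclopropene 25 (not isolated), via titanacyclopentadiene 26 (not isolated)
Conditions: Ti(OiPr)4 (1 equiv), iPrMgCl (2 equiv), 13, Et2O, −78 to −50 °C; then 24, −50 to −30 °C; then H2O, −78 °C to rt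
Reagents that add atoms: none
Why: Proposed new method: Ti(OiPr)4 and two equivalents of iPrMgCl should give the divalent titanium complex (η2-propene)Ti(OiPr)2, which exchanges propene for the unhindered methyl-capped C13'≡C14' alkyne of 13 to form titanacyclopropene 25, the terminal alkyne of 24 then inserts into the Ti–C13' bond to give titanacyclopentadiene 26, and water cleaves both Ti–C bonds with retention to release the C11'=C12'–C13'(CH3)=C14' diene. The closest known reaction type is the titanium alkoxide-mediated reductive cross-coupling of a preformed internal alkyne–titanium complex with a terminal alkyne to give an (E,E)-diene, which is here extended to two conjugated polyenynes. No ring of the target is closed and no stereocentre is formed; the only ring is the transient five-membered titanacycle, and the E geometry of both new double bonds follows from syn addition of titanium and carbon across each alkyne, which puts C10' trans to C13' and C15' trans to C12'. Site selectivity between the two alkynes of 13 should be secured by the shielding of C7≡C8 between the 2,6,6-trimethylcyclohexenyl ring and the C9 methyl group and by the use of one equivalent of titanium. Regioselectivity of C–C bond formation should be secured because both partners are 1,3-enynes whose bulky, conjugating alkenyl groups prefer the titanacycle positions next to titanium, so that the small groups (CH3 on C13', H on C12') end up on the two carbons that are joined. Cross- over homo-coupling should be secured by forming 25 completely at −50 °C before 24 is added.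

Step 17
Reactants: 27 (3R,5'R,6'R)-3-O-(tert-butyldimethylsilyl)-5',6'-bis-O-(trimethylsilyl)-7,8-didehydro-5',6'-dihydro-β,β-carotene-3,5',6'-triol
Product: 28 (3R,5'R,6'R)-7,8-didehydro-5',6'-dihydro-β,β-carotene-3,5',6'-triol (all-E)
Conditions: Bu4NF, AcOH, THF, 0 °C to rt, dark
Reagents that add atoms: none
Why: Buffered fluoride cleaves the secondary tert-butyldimethylsilyl ether and both tertiary trimethylsilyl ethers under non-acidic conditions that should neither ionise the allylic tertiary alcohol nor isomerise the polyene.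

**Compound list**

1 | (4R,6R)-4-hydroxy-2,2,6-trimethylcyclohexan-1-one | C[C@@H]1C[C@@H](O)CC(C)(C)C1=O | starting material
2 | (4R,6R)-4-[(tert-butyldimethylsilyl)oxy]-2,2,6-trimethylcyclohexan-1-one | C[C@@H]1C[C@@H](O[Si](C)(C)C(C)(C)C)CC(C)(C)C1=O | intermediate
3 | (4R)-4-[(tert-butyldimethylsilyl)oxy]-2,6,6-trimethylcyclohex-1-en-1-yl trifluoromethanesulfonate | CC1=C(OS(=O)(=O)C(F)(F)F)C(C)(C)C[C@H](O[Si](C)(C)C(C)(C)C)C1 | intermediate
4 | (2E)-3-methylpent-2-en-4-yn-1-ol | C#C/C(C)=C/CO | starting material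
5 | (2E)-5-[(4R)-4-[(tert-butyldimethylsilyl)oxy]-2,6,6-trimethylcyclohex-1-en-1-yl]-3-methylpent-2-en-4-yn-1-ol | CC1=C(C#C/C(C)=C/CO)C(C)(C)C[C@H](O[Si](C)(C)C(C)(C)C)C1 | intermediate
6 | (2E)-5-[(4R)-4-[(tert-butyldimethylsilyl)oxy]-2,6,6-trimethylcyclohex-1-en-1-yl]-3-methylpent-2-en-4-ynal | CC1=C(C#C/C(C)=C/C=O)C(C)(C)C[C@H](O[Si](C)(C)C(C)(C)C)C1 | intermediate
7 | diethyl [(2E)-3-cyano-2-methylprop-2-en-1-yl]phosphonate | CCOP(=O)(C/C(C)=C/C#N)OCC | starting material
8 | (2E,4E,6E)-9-[(4R)-4-[(tert-butyldimethylsilyl)oxy]-2,6,6-trimethylcyclohex-1-en-1-yl]-3,7-dimethylnona-2,4,6-trien-8-ynenitrile | CC1=C(C#C/C(C)=C/C=C/C(C)=C/C#N)C(C)(C)C[C@H](O[Si](C)(C)C(C)(C)C)C1 | intermediate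
9 | (2E,4E,6E)-9-[(4R)-4-[(tert-butyldimethylsilyl)oxy]-2,6,6-trimethylcyclohex-1-en-1-yl]-3,7-dimethylnona-2,4,6-trien-8-ynal | CC1=C(C#C/C(C)=C/C=C/C(C)=C/C=O)C(C)(C)C[C@H](O[Si](C)(C)C(C)(C)C)C1 | intermediate
10 | 1-bromobut-2-yne | CC#CCBr | starting material
11 | triethyl phosphite | CCOP(OCC)OCC | starting material
12 | diethyl but-2-yn-1-ylphosphonate | CC#CCP(=O)(OCC)OCC | intermediate
13 | (4R)-4-[(tert-butyldimethylsilyl)oxy]-2,6,6-trimethyl-1-[(3E,5E,7E,9E)-3,7-dimethyltrideca-3,5,7,9-tetraene-1,11-diyn-1-yl]cyclohex-1-ene (C24 half) | CC1=C(C#C/C(C)=C/C=C/C(C)=C/C=C/C#CC)C(C)(C)C[C@H](O[Si](C)(C)C(C)(C)C)C1 | intermediate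
14 | β-cyclocitral (2,6,6-trimethylcyclohex-1-ene-1-carbaldehyde) | CC1=C(C=O)C(C)(C)CCC1 | starting material
15 | β-cyclogeraniol ((2,6,6-trimethylcyclohex-1-en-1-yl)methanol) | CC1=C(CO)C(C)(C)CCC1 | intermediate
16 | [(1S,6S)-2,2,6-trimethyl-7-oxabicyclo[4.1.0]heptan-1-yl]methanol | OC[C@]12O[C@@]1(C)CCCC2(C)C | intermediate
17 | (1S,2R)-1-(hydroxymethyl)-2,6,6-trimethylcyclohexane-1,2-diol | OC[C@@]1(O)C(C)(C)CCC[C@@]1(C)O | intermediate
18 | (1R,2R)-1,2-dihydroxy-2,6,6-trimethylcyclohexane-1-carbaldehyde | O=C[C@@]1(O)C(C)(C)CCC[C@@]1(C)O | intermediate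
19 | dimethyl (2-oxopropyl)phosphonate | COP(=O)(CC(C)=O)OC | starting material
20 | (3E)-4-[(1R,2R)-1,2-dihydroxy-2,6,6-trimethylcyclohexyl]but-3-en-2-one | CC(=O)/C=C/[C@@]1(O)C(C)(C)CCC[C@@]1(C)O | intermediate
21 | diethyl [3-(trimethylsilyl)prop-2-yn-1-yl]phosphonate | CCOP(=O)(CC#C[Si](C)(C)C)OCC | starting material
22 | (1R,2R)-2,6,6-trimethyl-1-[(1E,3E)-3-methyl-6-(trimethylsilyl)hexa-1,3-dien-5-yn-1-yl]cyclohexane-1,2-diol | C[Si](C)(C)C#C/C=C(C)/C=C/[C@@]1(O)C(C)(C)CCC[C@@]1(C)O | intermediate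
23 | (1R,2R)-2,6,6-trimethyl-1-[(1E,3E)-3-methylhexa-1,3-dien-5-yn-1-yl]cyclohexane-1,2-diol | C#C/C=C(C)/C=C/[C@@]1(O)C(C)(C)CCC[C@@]1(C)O | intermediate
24 | (1R,2R)-2,6,6-trimethyl-1-[(1E,3E)-3-methylhexa-1,3-dien-5-yn-1-yl]-1,2-bis[(trimethylsilyl)oxy]cyclohexane (C16 half) | C#C/C=C(C)/C=C/[C@@]1(O[Si](C)(C)C)C(C)(C)CCC[C@@]1(C)O[Si](C)(C)C | intermediate
25 | titanacyclopropene: diisopropoxytitanium bonded to C13' and C14' of 13 | CC1=C(C#C/C(C)=C/C=C/C(C)=C/C=C/C2=C(C)[Ti]2(OC(C)C)OC(C)C)C(C)(C)C[C@H](O[Si](C)(C)C(C)(C)C)C1 | intermediate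
26 | titanacyclopentadiene: diisopropoxytitanium bonded to C14' and C11', new C12'–C13' bond in the ring | CC1=C(C#C/C(C)=C/C=C/C(C)=C/C=C/C2=C(C)C=C(/C=C(C)/C=C/[C@@]3(O[Si](C)(C)C)C(C)(C)CCC[C@@]3(C)O[Si](C)(C)C)[Ti]2(OC(C)C)OC(C)C)C(C)(C)C[C@H](O[Si](C)(C)C(C)(C)C)C1 | intermediate
27 | (3R,5'R,6'R)-3-O-(tert-butyldimethylsilyl)-5',6'-bis-O-(trimethylsilyl)-7,8-didehydro-5',6'-dihydro-β,β-carotene-3,5',6'-triol | CC1=C(C#C/C(C)=C/C=C/C(C)=C/C=C/C=C(C)/C=C/C=C(C)/C=C/[C@@]2(O[Si](C)(C)C)C(C)(C)CCC[C@@]2(C)O[Si](C)(C)C)C(C)(C)C[C@H](O[Si](C)(C)C(C)(C)C)C1 | intermediate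
28 | (3R,5'R,6'R)-7,8-didehydro-5',6'-dihydro-β,β-carotene-3,5',6'-triol (all-E) | CC1=C(C#C/C(C)=C/C=C/C(C)=C/C=C/C=C(C)/C=C/C=C(C)/C=C/[C@@]2(O)C(C)(C)CCC[C@@]2(C)O)C(C)(C)C[C@H](O)C1 | target

**Count and risks**

Total step count: 17.
Longest linear sequence: 9 steps (steps 1–6, 8, 16, 17 from 1; steps 9–17 from 14 are equally long).

Steps most likely to fail:

Step 16 (carries the label). What may go wrong: insertion of the terminal alkyne with the opposite regiochemistry, competing complexation of divalent titanium at C7≡C8 or along the polyene, proton transfer from the terminal alkyne to the titanacyclopropene, or protonolysis with allylic transposition toward vinylallenes. The fallback uses known chemistry, sets out from 13 and 24 and comes back at 27. Hydrozirconation of 13 with Cp2Zr(H)Cl in THF should place zirconium on the methyl-bearing C13' and give the C24 alkenylzirconocene chloride F1, which iodine converts with retention into the C24 (13'E)-alkenyl iodide F2. Hydrozirconation of the terminal alkyne of 24 gives the C16 (E)-alkenylzirconocene chloride F3, transmetalation with ZnCl2 gives the C16 alkenylzinc chloride F4, and Negishi coupling of F4 with F2 under Pd(PPh3)4 catalysis should give 27.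

Step 14. What may go wrong: poor control of the C9'=C10' geometry and competing enolisation of the methyl ketone by the basic propargyl anion. The fallback sets out from 18 and comes back at 22, and fixes the C9'=C10' geometry before the chain is attached. Wittig reaction of 3-(trimethylsilyl)propynal with ethyl 2-(triphenylphosphoranylidene)propanoate gives ethyl (2E)-2-methyl-5-(trimethylsilyl)pent-2-en-4-ynoate F5, and iBu2AlH reduction gives (2E)-2-methyl-5-(trimethylsilyl)pent-2-en-4-yn-1-ol F6. CBr4 and PPh3 then give [(3E)-5-bromo-4-methylpent-3-en-1-yn-1-yl]trimethylsilane F7, and Michaelis–Arbuzov reaction with triethyl phosphite gives diethyl [(2E)-2-methyl-5-(trimethylsilyl)pent-2-en-4-yn-1-yl]phosphonate F8. Horner–Wadsworth–Emmons reaction of lithiated F8 (LiN(SiMe3)2, THF) with aldehyde 18 forms C7'=C8' and gives 22, which is desilylated to 23 as in step 14.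

Step 8. What may go wrong: reaction of the ambident propargyl/allenyl phosphonate anion at its γ-carbon and incomplete E-selectivity at C15=C15'. The fallback sets out from 9 and comes back at 13. Takai olefination of 9 (CHI3, CrCl2, THF) gives the C21 (E)-alkenyl iodide F9, and Stille coupling of F9 with tributyl(prop-1-yn-1-yl)stannane (Pd(PPh3)4, CuI, DMF) gives 13.

**Further compounds**

F1 | step 16 | C24 alkenylzirconocene chloride (Zr on C13', H on C14', 13'E) | CC1=C(C#C/C(C)=C/C=C/C(C)=C/C=C/C=C(\C)[Zr](Cl)(C2C=CC=C2)C2C=CC=C2)C(C)(C)C[C@H](O[Si](C)(C)C(C)(C)C)C1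
F2 | step 16 | C24 (13'E)-alkenyl iodide, (4R)-4-[(tert-butyldimethylsilyl)oxy]-1-[(3E,5E,7E,9E,11E)-12-iodo-3,7-dimethyltrideca-3,5,7,9,11-pentaen-1-yn-1-yl]-2,6,6-trimethylcyclohex-1-ene | CC1=C(C#C/C(C)=C/C=C/C(C)=C/C=C/C=C(\C)I)C(C)(C)C[C@H](O[Si](C)(C)C(C)(C)C)C1
F3 | step 16 | C16 (E)-alkenylzirconocene chloride (Zr on C12') | Cl[Zr](/C=C/C=C(C)/C=C/[C@@]1(O[Si](C)(C)C)C(C)(C)CCC[C@@]1(C)O[Si](C)(C)C)(C2C=CC=C2)C2C=CC=C2
F4 | step 16 | C16 alkenylzinc chloride (Zn on C12') | Cl[Zn]/C=C/C=C(C)/C=C/[C@@]1(O[Si](C)(C)C)C(C)(C)CCC[C@@]1(C)O[Si](C)(C)C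
F5 | step 14 | ethyl (2E)-2-methyl-5-(trimethylsilyl)pent-2-en-4-ynoate | CCOC(=O)/C(C)=C/C#C[Si](C)(C)C
F6 | step 14 | (2E)-2-methyl-5-(trimethylsilyl)pent-2-en-4-yn-1-ol | OC/C(C)=C/C#C[Si](C)(C)C
F7 | step 14 | [(3E)-5-bromo-4-methylpent-3-en-1-yn-1-yl]trimethylsilane | BrC/C(C)=C/C#C[Si](C)(C)C
F8 | step 14 | diethyl [(2E)-2-methyl-5-(trimethylsilyl)pent-2-en-4-yn-1-yl]phosphonate | CCOP(=O)(C/C(C)=C/C#C[Si](C)(C)C)OCC
F9 | step 8 | C21 (E)-alkenyl iodide, (4R)-4-[(tert-butyldimethylsilyl)oxy]-1-[(3E,5E,7E,9E)-10-iodo-3,7-dimethyldeca-3,5,7,9-tetraen-1-yn-1-yl]-2,6,6-trimethylcyclohex-1-ene | CC1=C(C#C/C(C)=C/C=C/C(C)=C/C=C/I)C(C)(C)C[C@H](O[Si](C)(C)C(C)(C)C)C1
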